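The isoflavone is disconnected at C3–C1' and O1–C2, so that ring C closes in the same operation that attaches ring B. An ortho-hydroxyaryl enaminone built on the fully substituted ring A meets a ring B aryl radical released from a diazonium salt by photoredox catalysis: arylation at the enaminone α-carbon (future C3) is followed by attack of the C8a phenol oxygen on the aminomethylene carbon (future C2) and loss of dimethylamine. The feature exploited is that C3 is the only nucleophilic sp2 C–H of the precursor, because C5 to C8 of ring A all carry substituents. Ring A is masked as MOM ethers, ring B as pivalates.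

Key step: step 6

Remark on the chemistry: the target is achiral (isoflavone numbering O1, C2, C3, C4, C4a, C5–C8, C8a, C1'–C6' is used). A 2-aminophenyl ester shifts its acyl group from O to N as the free base, so the ring B amine is generated and diazotised only as its tetrafluoroborate salt. Closure of ring C on the iminium carbon is 6-exo-trig, since the C=N+ bond lies outside the new ring.

Step 1
Reactants: 1 2,4,6-trihydroxyacetophenone; 2 prenyl bromide (1-bromo-3-methylbut-2-ene; two equivalents, one for each prenyl group)
Product: 3 1-[2,4,6-trihydroxy-3,5-bis(3-methylbut-2-enyl)phenyl]ethanone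
Conditions: prenyl bromide (2.1 equiv in total, slow addition), 10% aq KOH, 0 °C to rt, argon; acidify; chromatography
Reagents that add atoms: prenyl bromide (the second equivalent of 2), CC(C)=CCBr
Why: Two successive base-mediated C-alkylations of the phloroglucinol phenolate (SN2 on the allylic bromide), one at each of the two free ring carbons C3 and C5, should give the 3,5-diprenyl ketone, because water solvates the phenolate oxygens and steers the ambident anion to react at carbon.

Step 2
Reactants: 3 1-[2,4,6-trihydroxy-3,5-bis(3-methylbut-2-enyl)phenyl]ethanone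
Product: 4 1-[2-hydroxy-4,6-bis(methoxymethoxy)-3,5-bis(3-methylbut-2-enyl)phenyl]ethanone
Conditions: MOMCl (2.3 equiv), iPr2NEt (3 equiv), CH2Cl2, 0 °C to rt
Reagents that add atoms: chloromethyl methyl ether, COCCl
Why: Williamson-type O-alkylation should cap the 4-OH and one of the two equivalent ortho hydroxyls, while the last ortho hydroxyl is tied in a hydrogen bond to the ketone carbonyl and stays free when the reagent is limited.

Step 3
Reactants: 4 1-[2-hydroxy-4,6-bis(methoxymethoxy)-3,5-bis(3-methylbut-2-enyl)phenyl]ethanone
Product: 5 (E)-3-(dimethylamino)-1-[2-hydroxy-4,6-bis(methoxymethoxy)-3,5-bis(3-methylbut-2-enyl)phenyl]prop-2-en-1-one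
Conditions: DMF dimethyl acetal (3 equiv), toluene, 85 °C; evaporate; short neutral alumina plug
Reagents that add atoms: N,N-dimethylformamide dimethyl acetal, COC(OC)N(C)C
Why: Condensation of the methyl ketone with the amide acetal (enaminone formation) should give the thermodynamically preferred E push-pull alkene, and the chelated phenol should escape O-methylation at this temperature.

Step 4
Reactants: 6 4-nitroresorcinol (4-nitrobenzene-1,3-diol)
Product: 7 4-nitro-1,3-phenylene bis(2,2-dimethylpropanoate)
Conditions: PivCl (2.3 equiv), Et3N (3 equiv), DMAP (5 mol%), CH2Cl2, 0 °C to rt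
Reagents that add atoms: pivaloyl chloride, CC(C)(C)C(=O)Cl
Why: DMAP-catalysed O-acylation of both phenols with an acid chloride is routine, and the bulky pivalate is chosen because it resists acyl transfer and aminolysis in the steps that follow.

Step 5
Reactants: 7 4-nitro-1,3-phenylene bis(2,2-dimethylpropanoate)
Product: 9 2,4-bis(pivaloyloxy)benzenediazonium tetrafluoroborate, via 2,4-bis(pivaloyloxy)anilinium tetrafluoroborate 8 (not isolated)
Conditions: H2 (1 atm), 10% Pd/C, HBF4·OEt2 (1.5 equiv), EtOH–THF, 0 °C to rt; filter under argon; then tBuONO (1.3 equiv), 0 °C; precipitate with Et2O, keep cold and dark, use at once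
Reagents that add atoms: tert-butyl nitrite, CC(C)(C)ON=O; tetrafluoroboric acid (as its diethyl ether complex), [H+].F[B-](F)(F)F
Why: Catalytic hydrogenation of the nitro group in the presence of HBF4 should deliver the amine directly as its ammonium salt, which cannot attack the neighbouring pivalate, and nitrosation of that salt with an alkyl nitrite (diazotisation) should then give the diazonium tetrafluoroborate.

Step 6
Reactants: 5 (E)-3-(dimethylamino)-1-[2-hydroxy-4,6-bis(methoxymethoxy)-3,5-bis(3-methylbut-2-enyl)phenyl]prop-2-en-1-one; 9 2,4-bis(pivaloyloxy)benzenediazonium tetrafluoroborate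
Product: 12 3-[2,4-bis(pivaloyloxy)phenyl]-5,7-bis(methoxymethoxy)-6,8-bis(3-methylbut-2-enyl)chromen-4-one, via iminium tetrafluoroborate 10 (not isolated), via 2-(dimethylamino)-3-arylchroman-4-one 11 (not isolated)
Conditions: eosin Y (free acid, 3 mol%), 9 (1.5 equiv, added over 2 h as a DMSO solution), degassed DMSO, green LEDs (525 nm), 20 °C, argon, no base
Reagents that add atoms: none
Why: Photoexcited eosin Y reduces diazonium salt 9 by one electron, N2 departs, and the ring B aryl radical adds to the α-carbon of enaminone 5 to make the C3–C1' bond; the α-amino radical is then oxidised (by the eosin Y radical cation or by 9 in a chain) to iminium ion 10. The closest known reaction type is the photoredox domino α-C–H arylation and chromone annulation of ortho-hydroxyaryl enaminones with arenediazonium salts, itself a Meerwein-type arylation of a push-pull alkene. Ring C closes by attack of the phenol oxygen on the iminium carbon of 10 to make the O1–C2 bond, a 6-exo-trig closure because the C=N+ bond lies outside the new ring, and aminal 11 then loses dimethylamine to give the aromatic pyranone. No stereocentre is created in 12; the centres at C2 and C3 of 10 and 11 are transient and erased by the elimination. The step needs chemoselectivity for the enaminone C=C over the two prenyl alkenes and their allylic C–H bonds, which the high nucleophilicity and low hindrance of the enaminone CH and the easy oxidation of the α-amino radical should secure, while ring A offers no aryl C–H to the radical. The pivalates keep O2' out of the ring closure and resist the liberated dimethylamine, slow addition of 9 holds back dark azo coupling at C3, and exclusion of oxygen avoids singlet-oxygen ene reactions of the prenyl groups under the dye.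

Step 7
Reactants: 12 3-[2,4-bis(pivaloyloxy)phenyl]-5,7-bis(methoxymethoxy)-6,8-bis(3-methylbut-2-enyl)chromen-4-one
Product: 14 3-(2,4-dihydroxyphenyl)-5,7-dihydroxy-6,8-bis(3-methylbut-2-enyl)chromen-4-one (EANPDB:LEGU_00069), via 3-(2,4-dihydroxyphenyl)-5,7-bis(methoxymethoxy)-6,8-bis(3-methylbut-2-enyl)chromen-4-one 13 (not isolated)
Conditions: K2CO3 (3 equiv), MeOH, rt, argon; then 3 M aq HCl (to about 1 M), 45 °C, monitored and stopped at full conversion
Reagents that add atoms: none
Why: Carbonate-mediated ester methanolysis should remove the two aryl pivalates, and after acidification the acid-catalysed acetal exchange of the MOM ethers with methanol should free the 5- and 7-hydroxyls, the trisubstituted prenyl alkenes being expected to tolerate dilute HCl at this temperature for the short time needed.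

Compound list
1 | 2,4,6-trihydroxyacetophenone | CC(=O)c1c(O)cc(O)cc1O | starting material
2 | prenyl bromide (1-bromo-3-methylbut-2-ene) | CC(C)=CCBr | starting material
3 | 1-[2,4,6-trihydroxy-3,5-bis(3-methylbut-2-enyl)phenyl]ethanone | CC(=O)c1c(O)c(CC=C(C)C)c(O)c(CC=C(C)C)c1O | intermediate
4 | 1-[2-hydroxy-4,6-bis(methoxymethoxy)-3,5-bis(3-methylbut-2-enyl)phenyl]ethanone | CC(=O)c1c(O)c(CC=C(C)C)c(OCOC)c(CC=C(C)C)c1OCOC | intermediate
5 | (E)-3-(dimethylamino)-1-[2-hydroxy-4,6-bis(methoxymethoxy)-3,5-bis(3-methylbut-2-enyl)phenyl]prop-2-en-1-one | CN(C)/C=C/C(=O)c1c(O)c(CC=C(C)C)c(OCOC)c(CC=C(C)C)c1OCOC | intermediate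
6 | 4-nitroresorcinol (4-nitrobenzene-1,3-diol) | O=[N+]([O-])c1ccc(O)cc1O | starting material
7 | 4-nitro-1,3-phenylene bis(2,2-dimethylpropanoate) | CC(C)(C)C(=O)Oc1ccc([N+](=O)[O-])c(OC(=O)C(C)(C)C)c1 | intermediate
8 | 2,4-bis(pivaloyloxy)anilinium tetrafluoroborate | CC(C)(C)C(=O)Oc1ccc([NH3+])c(OC(=O)C(C)(C)C)c1.F[B-](F)(F)F | intermediate (not isolated)
9 | 2,4-bis(pivaloyloxy)benzenediazonium tetrafluoroborate | CC(C)(C)C(=O)Oc1ccc([N+]#N)c(OC(=O)C(C)(C)C)c1.F[B-](F)(F)F | intermediate
10 | N-{2-[2,4-bis(pivaloyloxy)phenyl]-3-[2-hydroxy-4,6-bis(methoxymethoxy)-3,5-bis(3-methylbut-2-enyl)phenyl]-3-oxopropylidene}-N-methylmethanaminium tetrafluoroborate (racemic, transient) | C[N+](C)=CC(c1ccc(OC(=O)C(C)(C)C)cc1OC(=O)C(C)(C)C)C(=O)c1c(O)c(CC=C(C)C)c(OCOC)c(CC=C(C)C)c1OCOC.F[B-](F)(F)F | intermediate (not isolated)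
11 | 2-(dimethylamino)-3-[2,4-bis(pivaloyloxy)phenyl]-5,7-bis(methoxymethoxy)-6,8-bis(3-methylbut-2-enyl)chroman-4-one (racemic, cis and trans at C2/C3 not defined, both centres lost on elimination) | CN(C)C1Oc2c(CC=C(C)C)c(OCOC)c(CC=C(C)C)c(OCOC)c2C(=O)C1c1ccc(OC(=O)C(C)(C)C)cc1OC(=O)C(C)(C)C | intermediate (not isolated)
12 | 3-[2,4-bis(pivaloyloxy)phenyl]-5,7-bis(methoxymethoxy)-6,8-bis(3-methylbut-2-enyl)chromen-4-one | CC(C)=CCc1c(OCOC)c(CC=C(C)C)c2occ(-c3ccc(OC(=O)C(C)(C)C)cc3OC(=O)C(C)(C)C)c(=O)c2c1OCOC | intermediate
13 | 3-(2,4-dihydroxyphenyl)-5,7-bis(methoxymethoxy)-6,8-bis(3-methylbut-2-enyl)chromen-4-one | CC(C)=CCc1c(OCOC)c(CC=C(C)C)c2occ(-c3ccc(O)cc3O)c(=O)c2c1OCOC | intermediate (not isolated)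
14 | 3-(2,4-dihydroxyphenyl)-5,7-dihydroxy-6,8-bis(3-methylbut-2-enyl)chromen-4-one | CC(C)=CCc1c(O)c(CC=C(C)C)c2occ(-c3ccc(O)cc3O)c(=O)c2c1O | target

Total step count: 7 (three for the ring A enaminone, two for the ring B diazonium salt, the key step, one global deprotection).
Longest linear sequence: 5 steps (steps 1, 2, 3, 6, 7, from 2,4,6-trihydroxyacetophenone).

Steps most likely to fail

Step 6. The aryl radical may lose chemoselectivity, adding to a prenyl double bond or abstracting an allylic hydrogen. The diazonium ion may also couple ionically at the enaminone carbon in the dark, or decompose by participation of the ortho pivalate before electron transfer. The fallback sets out from 5 and comes back to the route at 14, using iodocyclisation and cross-coupling instead of radical arylation. Enaminone 5 is treated with I2 (1.05 equiv) and pyridine in CHCl3 at 0 °C, where the enaminone carbon should outpace the prenyl alkenes; this iodine-induced cyclisation should give 3-iodo-5,7-bis(methoxymethoxy)-6,8-bis(3-methylbut-2-enyl)chromen-4-one F1. Separately, commercial 4-bromoresorcinol is converted with MOMCl and iPr2NEt into 1-bromo-2,4-bis(methoxymethoxy)benzene F2, and Miyaura borylation (bis(pinacolato)diboron, Pd(dppf)Cl2, KOAc, dioxane, 85 °C) then gives 2-[2,4-bis(methoxymethoxy)phenyl]-4,4,5,5-tetramethyl-1,3,2-dioxaborolane F3. Suzuki–Miyaura coupling of F1 with F3 (Pd(PPh3)4, aq K2CO3, DME, 80 °C) should give 3-[2,4-bis(methoxymethoxy)phenyl]-5,7-bis(methoxymethoxy)-6,8-bis(3-methylbut-2-enyl)chromen-4-one F4, and 3 M HCl in MeOH at 45 °C then removes all four MOM groups and reaches 14.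

Step 5. Pivaloyl transfer from O to N may occur if any free amine or the hydroxylamine stage of the reduction escapes protonation, and the activated para ester may be lost from the diazonium ion by solvolysis. The fallback sets out from 6 and comes back at 8, carrying the nitrogen as a carbamate until acid releases it. Nitroarene 6 is hydrogenated (H2, 10% Pd/C, EtOAc) in the presence of Boc2O, which traps the amine as tert-butyl N-(2,4-dihydroxyphenyl)carbamate F5. Acylation with PivCl, Et3N and DMAP in CH2Cl2 then gives 4-[(tert-butoxycarbonyl)amino]-1,3-phenylene bis(2,2-dimethylpropanoate) F6. HBF4·OEt2 in CH2Cl2 at 0 °C cleaves the carbamate and gives anilinium salt 8 without passing through the free base, and salt 8 is diazotised with tBuONO as in step 5.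

Step 1. Over-alkylation to dearomatised gem-diprenyl dienones, O-alkylation and incomplete second prenylation may erode the supply of 3. The fallback sets out from 1 and comes back at 3. Friedel–Crafts prenylation with 2-methylbut-3-en-2-ol and BF3·OEt2 in dioxane at rt replaces the phenolate alkylation by electrophilic substitution with a prenyl cation. No phenolate is present, so the dienone pathway is closed, and short reaction time limits chroman formation. No further compound is made on this way (none F0).

Further compounds
F1 | step 6 | 3-iodo-5,7-bis(methoxymethoxy)-6,8-bis(3-methylbut-2-enyl)chromen-4-one | CC(C)=CCc1c(OCOC)c(CC=C(C)C)c2occ(I)c(=O)c2c1OCOC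
F2 | step 6 | 1-bromo-2,4-bis(methoxymethoxy)benzene | COCOc1ccc(Br)c(OCOC)c1
F3 | step 6 | 2-[2,4-bis(methoxymethoxy)phenyl]-4,4,5,5-tetramethyl-1,3,2-dioxaborolane | COCOc1ccc(B2OC(C)(C)C(C)(C)O2)c(OCOC)c1
F4 | step 6 | 3-[2,4-bis(methoxymethoxy)phenyl]-5,7-bis(methoxymethoxy)-6,8-bis(3-methylbut-2-enyl)chromen-4-one | CC(C)=CCc1c(OCOC)c(CC=C(C)C)c2occ(-c3ccc(OCOC)cc3OCOC)c(=O)c2c1OCOC
F5 | step 5 | tert-butyl N-(2,4-dihydroxyphenyl)carbamate | CC(C)(C)OC(=O)Nc1ccc(O)cc1O
F6 | step 5 | 4-[(tert-butoxycarbonyl)amino]-1,3-phenylene bis(2,2-dimethylpropanoate) | CC(C)(C)OC(=O)Nc1ccc(OC(=O)C(C)(C)C)cc1OC(=O)C(C)(C)C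
F0 | step 1 | none | none
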